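**Retrosynthetic overview** (ring A = monohydroxy ring: OH on C1, chain on C3, ether on C5; ring B = dihydroxy ring: ether O on C1, OH on C2 and C4, chain on C6)
- The target comes from its tri-O-methyl ether by BBr3 cleavage. Both benzene rings are bought, and the only ring made is the 20-membered macrocycle, closed in the penultimate step.
- The macrocycle comes from open-chain 2-[14-(3-methoxyphenyl)tetradecyl]-4,6-dimethoxyphenol. The oxygen on C1 of ring B is joined to C5 of ring A, which enters as a plain C–H, by a one-flask iridium C–H borylation/copper Chan–Lam coupling (a formal C–H/O–H macrocyclisation).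
- Enabling feature: ring A is 1,3,5-substituted, so in the precursor C5–H of ring A is the only arene C–H with no ortho neighbour. C3–H and C5–H of ring B are each flanked on both sides, and O1 of ring B is the only free OH.
- The phenol O1 comes from an aldehyde carbon by Baeyer–Villiger oxidation. The C14 tether is tetradeca-1,13-diene, joined to 3-bromoanisole and to 2-bromo-4,6-dimethoxybenzaldehyde by two hydroboration/B-alkyl Suzuki–Miyaura couplings.

Key step: step 5

Remark: the target has no stereocentre, and the 20-membered ring is taken to be large enough for both arenes to rotate freely, so no stereochemical element has to be set.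

**Step 1**
Reactants: 1 1-bromo-3,5-dimethoxybenzene
Product: 3 2-bromo-4,6-dimethoxybenzaldehyde, via aryl iminium salt 2 (not isolated)
Conditions: POCl3 (2 equiv), DMF, 0 °C to 90 °C; then H2O, 0 °C
Reagents that add atoms: N,N-dimethylformamide CN(C)C=O; water O
Why: Vilsmeier–Haack formylation attacks C2, which is para to one methoxy group and ortho to the other, rather than the more crowded C4 between the two methoxy groups, a regiochemistry well established for this arene.

**Step 2**
Reactants: 4 tetradeca-1,13-diene; 5 3-bromoanisole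
Product: 7 1-methoxy-3-(tetradec-13-en-1-yl)benzene, via alkenyl borane 6 (not isolated)
Conditions: 4 (4 equiv), 9-BBN (1 equiv), THF, 0 °C to rt; then 5, Pd(dppf)Cl2 (3 mol %), K3PO4 (aq), THF/DMF, 60 °C
Reagents that add atoms: none
Why: Anti-Markovnikov hydroboration followed by B-alkyl Suzuki–Miyaura coupling, in which a fourfold excess of the cheap diene keeps double hydroboration low and the unreacted hydrocarbon can be distilled off and reused.

**Step 3**
Reactants: 7 1-methoxy-3-(tetradec-13-en-1-yl)benzene; 3 2-bromo-4,6-dimethoxybenzaldehyde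
Product: 9 2,4-dimethoxy-6-[14-(3-methoxyphenyl)tetradecyl]benzaldehyde, via alkyl borane 8 (not isolated)
Conditions: 9-BBN (1.1 equiv), THF, rt; then K3PO4 (aq), 3, Pd(dppf)Cl2 (5 mol %), THF/DMF, 60 °C
Reagents that add atoms: none
Why: This is a second hydroboration/B-alkyl Suzuki–Miyaura coupling, in which the ortho-formyl group speeds oxidative addition of the bromide and the aqueous base is added before 3 so that no B–H is left to reduce the aldehyde.

**Step 4**
Reactants: 9 2,4-dimethoxy-6-[14-(3-methoxyphenyl)tetradecyl]benzaldehyde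
Product: 11 2-[14-(3-methoxyphenyl)tetradecyl]-4,6-dimethoxyphenol, via aryl formate 10 (not isolated)
Conditions: mCPBA (1.3 equiv), CH2Cl2, 0 °C to rt; then K2CO3 (cat.), MeOH, argon, rt
Reagents that add atoms: mCPBA OOC(=O)c1cccc(Cl)c1
Why: In this Baeyer–Villiger (Dakin-type) oxidation the ortho,para-dimethoxyaryl group migrates in preference to hydride, the formate shields the electron-rich ring from the peracid, and mild methanolysis under argon frees the only hydroxyl group of the molecule.

**Step 5**
Reactants: 11 2-[14-(3-methoxyphenyl)tetradecyl]-4,6-dimethoxyphenol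
Product: 14 tri-O-methyl ether of the target (20-membered diaryl ether macrocycle), via O,C-diboryl compound 12 (not isolated), via hydroxy boronate 13 (not isolated)
Conditions: [Ir(OMe)(cod)]2 (2.5 mol %), dtbpy (5 mol %), B2pin2 (1.3 equiv), THF, 80 °C, sealed; MeOH, then evaporation with toluene; then syringe-pump addition (16 h) to Cu(OAc)2 (3 equiv), B(OH)3 (3 equiv), pyridine (6 equiv), 4 Å MS, MeCN, 65 °C, argon, final 1.5 mM
Reagents that add atoms: none
Why: The iridium trisboryl catalyst (trivalent iridium) first converts the phenol O–H of ring B into O–Bpin, which masks it, and the HBpin set free then serves the C–H step, in which only C5–H of ring A reacts because it is the sole arene C–H of 11 without an ortho substituent (C4–H and C6–H of ring A have one, C2–H of ring A and C3–H and C5–H of ring B have two). Methanol then frees the phenol, the aryl group passes from boron to a divalent copper phenoxide, a second divalent copper oxidises this species to trivalent copper, and reductive elimination forms the bond between the ring B oxygen and C5 of ring A. The closest known reactions are the sequential iridium borylation/copper etherification of 1,3-disubstituted arenes and the Chan–Lam–Evans macrocyclisation of phenol-bearing arylboron compounds, run here in one flask as a formal C–H/O–H coupling. The 20-membered ring closes end to end by reductive elimination from a 21-membered cupracycle, helped by pseudo-high dilution and an unstrained C14 tether, and no stereocentre is formed. Chemoselectivity rests on 11 having a single free hydroxyl group, on di-ortho-substituted phenols being accepted in this coupling, and on boric acid binding the pinacol that otherwise slows transmetalation. Working under argon with excess Cu(OAc)2 as the only oxidant keeps O2 away from the electron-rich ring B.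

**Step 6**
Reactants: 14 tri-O-methyl ether of the target
Product: 15 target macrocyclic triol
Conditions: BBr3 (8 equiv), CH2Cl2, −78 °C to rt; then H2O
Reagents that add atoms: none
Why: Lewis-acid ether cleavage with BBr3 removes all three aryl methyl ethers by bromide attack on the methyl carbons, while the diaryl ether offers no sp3 carbon for such attack and stays intact.

**Compound list**
1 | 1-bromo-3,5-dimethoxybenzene | COc1cc(Br)cc(OC)c1 | starting material
2 | (2-bromo-4,6-dimethoxybenzylidene)dimethyliminium dichlorophosphate | COc1cc(Br)c(C=[N+](C)C)c(OC)c1.[O-]P(=O)(Cl)Cl | intermediate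
3 | 2-bromo-4,6-dimethoxybenzaldehyde | COc1cc(Br)c(C=O)c(OC)c1 | intermediate
4 | tetradeca-1,13-diene | C=CCCCCCCCCCCCC=C | starting material
5 | 3-bromoanisole | COc1cccc(Br)c1 | starting material
6 | 9-(tetradec-13-en-1-yl)-9-borabicyclo[3.3.1]nonane | C=CCCCCCCCCCCCCB1C2CCCC1CCC2 | intermediate
7 | 1-methoxy-3-(tetradec-13-en-1-yl)benzene | COc1cccc(CCCCCCCCCCCCC=C)c1 | intermediate
8 | 9-[14-(3-methoxyphenyl)tetradecyl]-9-borabicyclo[3.3.1]nonane | COc1cccc(CCCCCCCCCCCCCCB2C3CCCC2CCC3)c1 | intermediate
9 | 2,4-dimethoxy-6-[14-(3-methoxyphenyl)tetradecyl]benzaldehyde | COc1cccc(CCCCCCCCCCCCCCc2cc(OC)cc(OC)c2C=O)c1 | intermediate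
10 | 2,4-dimethoxy-6-[14-(3-methoxyphenyl)tetradecyl]phenyl formate | COc1cccc(CCCCCCCCCCCCCCc2cc(OC)cc(OC)c2OC=O)c1 | intermediate
11 | 2-[14-(3-methoxyphenyl)tetradecyl]-4,6-dimethoxyphenol | COc1cccc(CCCCCCCCCCCCCCc2cc(OC)cc(OC)c2O)c1 | intermediate
12 | O-Bpin aryl borate of 11 that also carries Bpin on C5 of ring A | COc1cc(CCCCCCCCCCCCCCc2cc(OC)cc(OC)c2OB2OC(C)(C)C(C)(C)O2)cc(c1)B1OC(C)(C)C(C)(C)O1 | intermediate
13 | 2-{14-[3-methoxy-5-(4,4,5,5-tetramethyl-1,3,2-dioxaborolan-2-yl)phenyl]tetradecyl}-4,6-dimethoxyphenol | COc1cc(CCCCCCCCCCCCCCc2cc(OC)cc(OC)c2O)cc(c1)B1OC(C)(C)C(C)(C)O1 | intermediate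
14 | tri-O-methyl ether of the target (ring A: 1-OMe, 3-chain, 5-O; ring B: 1-O, 2-OMe, 4-OMe, 6-chain; rings joined by the ether O and by (CH2)14) | COc1cc2cc(c1)Oc1c(OC)cc(OC)cc1CCCCCCCCCCCCCC2 | intermediate
15 | target macrocyclic triol (as 14, with OH in place of each OMe) | Oc1cc2cc(c1)Oc1c(O)cc(O)cc1CCCCCCCCCCCCCC2 | target

**Total step count:** 6
**Longest linear sequence:** 5 steps (step 1 or step 2, then steps 3, 4, 5 and 6)

**Steps most likely to fail**

1. **Step 5.** Oxidation of the electron-rich ring B phenol by divalent copper, protodeboronation of ring A and intermolecular coupling may outrun the slow closure of the 20-membered ring.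
 - The fallback replaces the oxidative C–H route by a redox-neutral Buchwald–Hartwig-type C–O coupling of a pre-installed chloride. It closes the ring at the same O–C5 bond.
 - It sets out from borane 6 (made from 4 as in step 2) and comes back at 14.
 - Borane 6 is coupled at the C–Br bond of commercial 1-bromo-3-chloro-5-methoxybenzene (Pd(dppf)Cl2, K3PO4, THF/DMF, 60 °C; the C–Cl bond is inert here) to give 1-chloro-3-methoxy-5-(tetradec-13-en-1-yl)benzene F1.
 - 9-BBN turns F1 into 9-[14-(3-chloro-5-methoxyphenyl)tetradecyl]-9-borabicyclo[3.3.1]nonane F2, which is coupled with 3 to give 2-[14-(3-chloro-5-methoxyphenyl)tetradecyl]-4,6-dimethoxybenzaldehyde F3.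
 - mCPBA gives 2-[14-(3-chloro-5-methoxyphenyl)tetradecyl]-4,6-dimethoxyphenyl formate F4, and methanolysis gives 2-[14-(3-chloro-5-methoxyphenyl)tetradecyl]-4,6-dimethoxyphenol F5.
 - Slow addition of F5 to Pd(OAc)2, t-BuXPhos and K3PO4 in toluene at 100 °C under argon (about 2 mM) should close the ring to 14 without any oxidant.

2. **Step 4.** Hydride rather than aryl migration in the crowded Criegee adduct, and over-oxidation of the freed phenol toward a quinone, may erode the material.
 - The fallback installs O1 by C–B oxidation instead of through the aldehyde.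
 - It sets out from borane 8 (made from 7 as in step 3) and bromide 1, and comes back at 11.
 - Borane 8 is coupled with 1 (Pd(dppf)Cl2, K3PO4, THF/DMF, 60 °C) to give 1-[14-(3,5-dimethoxyphenyl)tetradecyl]-3-methoxybenzene F6.
 - NBS (1 equiv, MeCN, 0 °C) brominates the far more electron-rich dimethoxy ring, para to one methoxy group and next to the chain, to give 2-bromo-1,5-dimethoxy-3-[14-(3-methoxyphenyl)tetradecyl]benzene F7.
 - Bromine–lithium exchange (n-BuLi, THF, −78 °C) and trapping with B(OMe)3 give dimethyl {2,4-dimethoxy-6-[14-(3-methoxyphenyl)tetradecyl]phenyl}boronate F8.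
 - H2O2/NaOH at 0 °C oxidises the C–B bond of F8 to the phenol 11.

3. **Step 2.** Double hydroboration of the diene, migration of the remaining alkene under palladium hydride species, and a tedious separation of hydrocarbon-like products may spoil the statistical monofunctionalisation.
 - The fallback builds the chain from a C11 unit with two different ends.
 - It sets out from 5 and comes back at 7.
 - Commercial 11-bromoundec-1-ene is hydroborated with 9-BBN to give 9-(11-bromoundecyl)-9-borabicyclo[3.3.1]nonane F9.
 - Coupling of F9 with 5 (Pd(dppf)Cl2, K3PO4, THF/DMF, 50 °C; the primary alkyl bromide is inert to this catalyst) gives 1-(11-bromoundecyl)-3-methoxybenzene F10.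
 - Allylmagnesium bromide with Li2CuCl4 (cat.) in THF at 0 °C (Kochi-type copper-catalysed Grignard coupling) adds the last three carbons to give 7.

**Further compounds**
F1 | step 5 | 1-chloro-3-methoxy-5-(tetradec-13-en-1-yl)benzene | COc1cc(Cl)cc(CCCCCCCCCCCCC=C)c1
F2 | step 5 | 9-[14-(3-chloro-5-methoxyphenyl)tetradecyl]-9-borabicyclo[3.3.1]nonane | COc1cc(Cl)cc(CCCCCCCCCCCCCCB2C3CCCC2CCC3)c1
F3 | step 5 | 2-[14-(3-chloro-5-methoxyphenyl)tetradecyl]-4,6-dimethoxybenzaldehyde | COc1cc(Cl)cc(CCCCCCCCCCCCCCc2cc(OC)cc(OC)c2C=O)c1
F4 | step 5 | 2-[14-(3-chloro-5-methoxyphenyl)tetradecyl]-4,6-dimethoxyphenyl formate | COc1cc(Cl)cc(CCCCCCCCCCCCCCc2cc(OC)cc(OC)c2OC=O)c1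
F5 | step 5 | 2-[14-(3-chloro-5-methoxyphenyl)tetradecyl]-4,6-dimethoxyphenol | COc1cc(Cl)cc(CCCCCCCCCCCCCCc2cc(OC)cc(OC)c2O)c1
F6 | step 4 | 1-[14-(3,5-dimethoxyphenyl)tetradecyl]-3-methoxybenzene | COc1cccc(CCCCCCCCCCCCCCc2cc(OC)cc(OC)c2)c1
F7 | step 4 | 2-bromo-1,5-dimethoxy-3-[14-(3-methoxyphenyl)tetradecyl]benzene | COc1cccc(CCCCCCCCCCCCCCc2cc(OC)cc(OC)c2Br)c1
F8 | step 4 | dimethyl {2,4-dimethoxy-6-[14-(3-methoxyphenyl)tetradecyl]phenyl}boronate | COc1cccc(CCCCCCCCCCCCCCc2cc(OC)cc(OC)c2B(OC)OC)c1
F9 | step 2 | 9-(11-bromoundecyl)-9-borabicyclo[3.3.1]nonane | BrCCCCCCCCCCCB1C2CCCC1CCC2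
F10 | step 2 | 1-(11-bromoundecyl)-3-methoxybenzene | COc1cccc(CCCCCCCCCCCBr)c1
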